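**Retrosynthetic overview** (drimane numbering: ring A = C1–C5 + C10, ring B = C5–C10, C11 = exocyclic carbon bearing Cl and the arene; β = face of the C10 methyl)
- Target ⇒ bis-MOM ether ⇒ C11–Cl from a C11 enol triflate of the same geometry ⇒ 1,4-hydrosilylation of a C8=C9–C11(=O)Ar enone, which sets C8 and the alkene geometry together.
- Enone ⇒ C9 enol triflate + CO + aryl stannane (arene from 5-bromovanillin); C9 ketone ⇒ trans 6,9-dione by removal of the C6 oxygen through its enol triflate.
- The route rests on ring B: C9 sits between the methyl-bearing C8 and C10, and ring A carries the C4 gem-dimethyl group. That is the pattern of 2,6-dimethyl-1,4-benzoquinone (ring B, bought) plus 4-methylpenta-1,3-diene, joined by a [4+2] that forms C1–C10 and C4–C5.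
- Ring order: ring B comes preformed, ring A is closed in step 1, the arene is attached in step 10.

Key step: step 1

Assumption: the face selection of the (R)-oxazaborolidinium catalyst is taken from its behaviour with other quinones, enones and acrylates bound through an α-C–H contact; if adduct 3 proves to be the C10 antipode, the (S)-catalyst is used and nothing else changes.

**Step 1**
Reactants: 1 2,6-dimethyl-1,4-benzoquinone; 2 4-methylpenta-1,3-diene
Product: 3 cis-fused 4,4,8,10-tetramethyldecalin-2,7-diene-6,9-dione (5β-H, 10β-Me)
Conditions: (R)-3,3-diphenyl-1-(2-methylphenyl)tetrahydro-1H,3H-pyrrolo[1,2-c][1,3,2]oxazaborole (20 mol%), HNTf2 (17 mol%), 2 (4 equiv, slow addition), CH2Cl2, −78 → −40 °C; Et3N quench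
Reagents that add atoms: none
Why: The N-protonated oxazaborolidine binds the unhindered carbonyl oxygen of 1 (future C6=O) at boron, syn to the adjacent ring C–H (future C5–H), so the methyl-bearing β-carbon (future C10) becomes the electrophilic site; the CH2 terminus of 2 bonds there and the CMe2 terminus bonds to the neighbouring CH in a concerted but strongly asynchronous suprafacial [4+2] cycloaddition. The closest known reaction type is the chiral oxazaborolidinium-catalysed Diels–Alder reaction of 2,6-dialkyl-1,4-benzoquinones with acyclic dienes, here applied to a diene with a (Z)-methyl terminus. Ring A (C1–C5, C10) is closed by intermolecular [4+2] annulation, C1–C10 and C4–C5 being formed in the one step as a six-membered carbocycle. C10 is set by the catalyst, whose gem-diphenyl group screens one face of the bound C=C, and C5 is set cis to the C10 methyl by the suprafacial addition (it is inverted in step 2). The step needs regioselectivity (C1 to C10, not C1 to C5), secured by Lewis acid binding at the carbonyl without flanking methyl groups and by the larger HOMO coefficient at the CH2 terminus; site selectivity is no issue because the two C=C bonds of 1 are interchanged by its twofold axis. The advanced C1–C10 bonding should tolerate a diene that cannot become fully planar s-cis, and the slight deficit of HNTf2 leaves no free acid to oligomerise 2.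

**Step 2**
Reactants: 3 cis-fused enedione adduct
Product: 5 trans-4,4,8,10-tetramethyldecalin-6,9-dione (5α-H 8α-Me), via cis-fused saturated dione 4 (not isolated)
Conditions: H2 (1 atm), Pd/C (10%), MeOH, rt; filter; NaOMe (0.5 equiv), MeOH, 50 °C, Ar
Reagents that add atoms: none
Why: Heterogeneous hydrogenation saturates the enedione C7=C8 and the ring A C2=C3 bonds without touching the ketones, and reversible enolisation of the C6 ketone (base epimerisation of a cis-fused quinone Diels–Alder adduct) should then bring C5 to the trans-decalin, because either chair form of the cis isomer places C6 axial on ring A or the gem-dimethyl carbon axial on ring B; C8 settles with its methyl equatorial.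

**Step 3**
Reactants: 5 trans-dione
Product: 7 trans-4,4,8,10-tetramethyl-9-oxodecal-6-en-6-yl triflate, via potassium C6 enolate 6 (not isolated)
Conditions: KN(SiMe3)2 (1.05 equiv), THF, −78 °C; PhNTf2, −78 → 0 °C
Reagents that add atoms: N-phenylbis(trifluoromethanesulfonimide), O=S(=O)(N(c1ccccc1)S(=O)(=O)C(F)(F)F)C(F)(F)F
Why: Kinetic deprotonation by the bulky amide should take the accessible axial C7–H next to C6 (C5–H and C8–H are tertiary and screened) and O-sulfonylation gives the enol triflate; this enol triflate formation keeps C6 trigonal, so no tetrahedral intermediate has to form under the syn-axial C4 and C10 methyls, which would hamper thioketal or hydrazone formation.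

**Step 4**
Reactants: 7 C6 enol triflate
Product: 8 trans-4,4,8,10-tetramethyldecal-6-en-9-one
Conditions: Pd(OAc)2 (5 mol%), PPh3 (10 mol%), HCO2H (2 equiv), Et3N (3 equiv), DMF, 60 °C
Reagents that add atoms: none
Why: Palladium-catalysed formate reduction of an enol triflate: oxidative addition to zerovalent palladium, formate exchange, decarboxylation to a palladium hydride and reductive elimination replace OTf by H.

**Step 5**
Reactants: 8 alkene ketone
Product: 9 trans-4,4,8,10-tetramethyldecalin-9-one (5α-H, 10β-Me)
Conditions: H2 (1 atm), Pd/C (10%), EtOAc, rt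
Reagents that add atoms: none
Why: Catalytic hydrogenation of the disubstituted C6=C7 bond (and of any conjugated C7=C8 isomer formed in step 4) leaves the hindered C9 ketone; the C8 configuration is of no consequence because step 6 erases it.

**Step 6**
Reactants: 9 C9 ketone
Product: 11 trans-4,4,8,10-tetramethyldecal-8-en-9-yl triflate, via potassium C9 enolate 10 (not isolated)
Conditions: KN(SiMe3)2 (1.3 equiv), THF, 0 °C; PhNTf2, 0 °C → rt
Reagents that add atoms: N-phenylbis(trifluoromethanesulfonimide), O=S(=O)(N(c1ccccc1)S(=O)(=O)C(F)(F)F)C(F)(F)F
Why: C10 is quaternary, so C8–H is the only α-hydrogen and enolisation is regiospecific; O-triflation of the enolate gives the tetrasubstituted enol triflate, as for 2,2,6-trimethylcyclohexanone.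

**Step 7**
Reactants: 12 5-bromovanillin
Product: 14 2-bromo-6-methoxybenzene-1,4-diol, via aryl formate 13 (not isolated)
Conditions: H2O2 (30% aq., 1.3 equiv), H2SO4 (cat.), MeOH, rt, N2
Reagents that add atoms: hydrogen peroxide, OO
Why: Acid-catalysed Dakin oxidation: the hydroperoxide adduct of the aldehyde rearranges with migration of the electron-rich aryl group to the aryl formate, which methanol cleaves to the hydroquinone; acidic medium avoids air oxidation of the product.

**Step 8**
Reactants: 14 bromomethoxyhydroquinone
Product: 15 1-bromo-3-methoxy-2,5-bis(methoxymethoxy)benzene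
Conditions: NaH (2.5 equiv), DMF, 0 °C; MOMCl (2.4 equiv), 0 °C → rt
Reagents that add atoms: chloromethyl methyl ether, COCCl
Why: Williamson etherification of both phenoxides with the reactive α-chloro ether; the MOM ethers should survive the organolithium, palladium, rhodium, fluoride and nickel steps and leave under mild acid.

**Step 9**
Reactants: 15 aryl bromide
Product: 17 [3-methoxy-2,5-bis(methoxymethoxy)phenyl]trimethylstannane, via aryllithium 16 (not isolated)
Conditions: n-BuLi (1.05 equiv), THF, −78 °C; Me3SnCl, −78 °C → rt
Reagents that add atoms: chlorotrimethylstannane, C[Sn](C)(C)Cl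
Why: Bromine–lithium exchange is faster than ortho-deprotonation and gives the aryllithium held by the ortho MOM oxygen, which is stannylated at tin.

**Step 10**
Reactants: 11 C9 enol triflate; 17 aryl stannane
Product: 18 aryl enone, [3-methoxy-2,5-bis(methoxymethoxy)phenyl] (trans-4,4,8,10-tetramethyldecal-8-en-9-yl) ketone
Conditions: Pd(PPh3)4 (5 mol%), LiCl (3 equiv), CO (3 atm), 1,4-dioxane, 80 °C
Reagents that add atoms: carbon monoxide, [C-]#[O+]
Why: Carbonylative Stille coupling: oxidative addition of the enol triflate, CO insertion (favoured because it relieves crowding at the tetrasubstituted alkenylpalladium), tin-to-palladium transfer of the aryl group and reductive elimination give the ketone; known for 2,6,6-trimethylcyclohexenyl-type triflates.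

**Step 11**
Reactants: 18 aryl enone
Product: 19 (E)-triethylsilyl enol ether with C9=C11 exocyclic, 8β-Me, O cis to C8 and aryl cis to C10
Conditions: RhCl(PPh3)3 (5 mol%), Et3SiH (3 equiv), toluene, 80 °C
Reagents that add atoms: triethylsilane, CC[SiH](CC)CC
Why: Rhodium-catalysed 1,4-hydrosilylation: silicon goes to the carbonyl oxygen and the rhodium hydride delivers H to C8 within the s-cis O=C11–C9=C8 array, so oxygen ends cis to C8 (E enol ether), and H enters C8 from the α face opposite the axial C10 methyl, which sets the 8β-methyl stereocentre.

**Step 12**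
Reactants: 19 silyl enol ether
Product: 21 (E)-C11 enol triflate, via cesium enolate 20 (not isolated)
Conditions: CsF (2 equiv, anhydrous), PhNTf2 (1.5 equiv), DME, rt
Reagents that add atoms: N-phenylbis(trifluoromethanesulfonimide), O=S(=O)(N(c1ccccc1)S(=O)(=O)C(F)(F)F)C(F)(F)F
Why: Fluoride-mediated conversion of a silyl enol ether to an enol triflate: fluoride cleaves the Si–O bond and the tetrasubstituted enolate, which has no α-hydrogen pathway for isomerisation in the absence of proton sources, is O-triflated in situ with its geometry kept.

**Step 13**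
Reactants: 21 C11 enol triflate
Product: 22 (E)-alkenyl chloride bis-MOM ether
Conditions: Ni(cod)2 [bis(cycloocta-1,5-diene)nickel] (10 mol%), LiCl (3 equiv), DMA–THF (1:3), rt
Reagents that add atoms: lithium chloride, [Li+].[Cl-]
Why: Nickel-catalysed halide exchange of an enol triflate: oxidative addition of C–OTf to zerovalent nickel, triflate/chloride exchange and C–Cl reductive elimination at the same carbon should carry the alkene geometry (Cl cis to C8) over.

**Step 14**
Reactants: 22 bis-MOM ether
Product: 23 target, 2-{(E)-chloro[(2S,4aS,8aS)-2,5,5,8a-tetramethyloctahydronaphthalen-1(2H)-ylidene]methyl}-6-methoxybenzene-1,4-diol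
Conditions: HCl (1.25 M in MeOH, degassed), 0 °C → rt, Ar
Reagents that add atoms: none
Why: Acid-catalysed acetal exchange with methanol removes both MOM groups as dimethoxymethane; the tetrasubstituted chloroalkene, twisted out of conjugation with the arene, should not be protonated by dilute acid, and argon protects the hydroquinone.

**Compound list**
1 | 2,6-dimethyl-1,4-benzoquinone | CC1=CC(=O)C=C(C)C1=O | starting material
2 | 4-methylpenta-1,3-diene | CC(C)=CC=C | starting material
3 | cis-fused 4,4,8,10-tetramethyldecalin-2,7-diene-6,9-dione (5β-H, 10β-Me) | O=C2C(C)=CC(=O)[C@@H]3C(C)(C)C=CC[C@]23C | intermediate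
4 | cis-4,4,8,10-tetramethyldecalin-6,9-dione (5β-H, C8 epimers) | O=C2C(C)CC(=O)[C@@H]3C(C)(C)CCC[C@]23C | intermediate (not isolated)
5 | trans-4,4,8,10-tetramethyldecalin-6,9-dione (5α-H, 8α-Me) | O=C2[C@H](C)CC(=O)[C@H]3C(C)(C)CCC[C@]23C | intermediate
6 | potassium 6-en-6-olate of 5 | O=C2[C@H](C)C=C([O-])[C@H]3C(C)(C)CCC[C@]23C.[K+] | intermediate (not isolated)
7 | trans-4,4,8,10-tetramethyl-9-oxodecal-6-en-6-yl triflate | O=C2[C@H](C)C=C(OS(=O)(=O)C(F)(F)F)[C@H]3C(C)(C)CCC[C@]23C | intermediate
8 | trans-4,4,8,10-tetramethyldecal-6-en-9-one | O=C2[C@H](C)C=C[C@H]3C(C)(C)CCC[C@]23C | intermediate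
9 | trans-4,4,8,10-tetramethyldecalin-9-one (8α-Me drawn; C8 of no consequence) | O=C2[C@H](C)CC[C@H]3C(C)(C)CCC[C@]23C | intermediate
10 | potassium 8-en-9-olate of 9 | [O-]C2=C(C)CC[C@H]3C(C)(C)CCC[C@]23C.[K+] | intermediate (not isolated)
11 | trans-4,4,8,10-tetramethyldecal-8-en-9-yl triflate | O=S(=O)(OC2=C(C)CC[C@H]3C(C)(C)CCC[C@]23C)C(F)(F)F | intermediate
12 | 5-bromovanillin | COc1cc(C=O)cc(Br)c1O | starting material
13 | 3-bromo-4-hydroxy-5-methoxyphenyl formate | COc1cc(OC=O)cc(Br)c1O | intermediate (not isolated)
14 | 2-bromo-6-methoxybenzene-1,4-diol | COc1cc(O)cc(Br)c1O | intermediate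
15 | 1-bromo-3-methoxy-2,5-bis(methoxymethoxy)benzene | COCOc1cc(Br)c(OCOC)c(OC)c1 | intermediate
16 | [3-methoxy-2,5-bis(methoxymethoxy)phenyl]lithium | [Li]c1cc(OCOC)cc(OC)c1OCOC | intermediate (not isolated)
17 | [3-methoxy-2,5-bis(methoxymethoxy)phenyl]trimethylstannane | COCOc1cc([Sn](C)(C)C)c(OCOC)c(OC)c1 | intermediate
18 | aryl (decal-8-en-9-yl) ketone | COCOc1cc(C(=O)C2=C(C)CC[C@H]3C(C)(C)CCC[C@]23C)c(OCOC)c(OC)c1 | intermediate
19 | (E)-triethylsilyl enol ether (8β-Me, O cis to C8) | COCOc1cc(/C(O[Si](CC)(CC)CC)=C2/[C@@H](C)CC[C@H]3C(C)(C)CCC[C@]23C)c(OCOC)c(OC)c1 | intermediate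
20 | cesium (E)-enolate | COCOc1cc(/C([O-])=C2/[C@@H](C)CC[C@H]3C(C)(C)CCC[C@]23C)c(OCOC)c(OC)c1.[Cs+] | intermediate (not isolated)
21 | (E)-C11 enol triflate | COCOc1cc(/C(OS(=O)(=O)C(F)(F)F)=C2/[C@@H](C)CC[C@H]3C(C)(C)CCC[C@]23C)c(OCOC)c(OC)c1 | intermediate
22 | (E)-alkenyl chloride bis-MOM ether | COCOc1cc(/C(Cl)=C2/[C@@H](C)CC[C@H]3C(C)(C)CCC[C@]23C)c(OCOC)c(OC)c1 | intermediate
23 | CNP0162917.1 | COc1cc(O)cc(/C(Cl)=C2/[C@@H](C)CC[C@H]3C(C)(C)CCC[C@]23C)c1O | target

**Step count**
Total: 14 steps. Longest linear sequence: 11 steps (steps 1–6 and 10–14, from 1 and 2); the arene branch is steps 7–9.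

**Steps most likely to fail**

Step 1. The (Z)-methyl group keeps diene 2 out of the s-cis conformation, so the cycloaddition may be slower than acid-initiated oligomerisation of the diene, and face discrimination with this untested diene may be incomplete. The fallback sets out from 1 and replaces 2 by the far more nucleophilic 4-methyl-2-(triisopropylsilyloxy)penta-1,3-diene F1, made from mesityl oxide with LiN(i-Pr)2 and triisopropylsilyl triflate. Under the same oxazaborolidinium catalysis it should add through a Mukaiyama–Michael addition and ring closure that needs no planar s-cis diene, with the same regiochemistry, to give the C2 silyl enol ether adduct F2. CsF and PhNTf2 in DME convert the silyl enol ether regiospecifically into the C2 enol triflate adduct F3. Pd(OAc)2, PPh3, HCO2H and Et3N then reduce the triflate to 3, where the route is rejoined; any over-reduction of C7=C8 is harmless because step 2 saturates that bond.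

Step 11. The enone is twisted out of conjugation by the C8 methyl and the C10 quaternary centre. The rhodium hydride may therefore fail to engage the tetrasubstituted C8=C9 bond, 1,2-hydrosilylation of the carbonyl may take over, or delivery through an s-trans conformer may put oxygen cis to C10. The fallback sets out from 18 and uses electron transfer instead of hydrometalation: Li (2.2 equiv) in NH3–THF with t-BuOH (1 equiv) at −78 °C (Birch-type enone reduction). The β-carbanion should be protonated at C8 on the α face, and lithium bridging between oxygen and C8 in the dianion should hold the s-cis-derived geometry, giving the lithium (E)-enolate F4. After removal of ammonia it is trapped with N-(5-chloropyridin-2-yl)bis(trifluoromethanesulfonyl)imide in THF at 0 °C to give 21, where the route is rejoined.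

Step 13. Oxidative addition at the crowded tetrasubstituted α-aryl enol triflate may be slow, and the alkenylnickel intermediate may lose its geometry before the C–Cl bond forms. The fallback sets out from 21 and separates the two events: Pd(PPh3)4, Me3SnSnMe3 and LiCl in 1,4-dioxane at 90 °C should give the (E)-alkenyltrimethylstannane F5, which can be purified and its geometry checked. CuCl2 (2.2 equiv) in THF at rt then replaces tin by chlorine at the same carbon with retention, giving 22, where the route is rejoined.

**Further compounds**
F1 | step 1 | 4-methyl-2-(triisopropylsilyloxy)penta-1,3-diene | C=C(O[Si](C(C)C)(C(C)C)C(C)C)C=C(C)C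
F2 | step 1 | cis-fused enedione adduct with C2 triisopropylsilyl enol ether | O=C2C(C)=CC(=O)[C@@H]3C(C)(C)C=C(O[Si](C(C)C)(C(C)C)C(C)C)C[C@]23C
F3 | step 1 | cis-fused enedione adduct with C2 enol triflate | O=C2C(C)=CC(=O)[C@@H]3C(C)(C)C=C(OS(=O)(=O)C(F)(F)F)C[C@]23C
F4 | step 11 | lithium (E)-enolate of the 8β-methyl aryl ketone | COCOc1cc(/C([O-])=C2/[C@@H](C)CC[C@H]3C(C)(C)CCC[C@]23C)c(OCOC)c(OC)c1.[Li+]
F5 | step 13 | (E)-alkenyltrimethylstannane | COCOc1cc(/C([Sn](C)(C)C)=C2/[C@@H](C)CC[C@H]3C(C)(C)CCC[C@]23C)c(OCOC)c(OC)c1
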